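Of the starting material charged, the dawn run at 2.50 h shows 30.6% as target and 29.2% as isomer of the product A, and the noon run shows 29.3% and 28.5%.

| setting | dawn | noon | flask |
|---|---|---|---|
| starting material | 12 mM | 17 mM | 23 mM |
| remark | run made earlier | run made earlier |  |
| time |  |  | 3.0 h |

| run | time / h | target / % | isomer of the product A / % |
|---|---|---|---|
| dawn | 0.417 | 41.3 | 10.1 |
| dawn | 0.833 | 37.3 | 17.4 |
| dawn | 1.33 | 33.7 | 22.9 |
| dawn | 1.50 | 32.3 | 23.5 |
| dawn | 2.00 | 32.4 | 27.2 |
| dawn | 2.50 | 30.6 | 29.2 |
| noon | 0.200 | 39.4 | 6.0 |
| noon | 0.333 | 39.0 | 8.2 |
| noon | 0.500 | 38.2 | 11.3 |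
| noon | 0.833 | 35.5 | 16.9 |
| noon | 1.33 | 32.2 | 22.5 |
| noon | 2.50 | 29.3 | 28.5 |

(standard deviation of a reading: 0.5 percentage points)



1. share of target in target plus isomer of the product A at 25 s
2. share of target in target plus isomer of the product A at 8.0 min
3. share of target in target plus isomer of the product A at 3.0 h

For whoever takes over this flask: I follow [isomer of the product A]/[target] at equal times, and I call it the split. At that last reading dawn gives 0.954 and noon 0.973, a gap far smaller than the split itself. So I carry the split of the two runs over to this flask with its larger charge; as a ratio, it does not tell how much target or isomer of the product A stands in the flask.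

Averaged over both runs, the split is 0.471 at 0.833 h, 0.689 at 1.33 h and 0.963 at 2.50 h. Its slope falls from 0.438 /h to 0.234 /h, a factor of 0.535. The middle of the last stretch lies equally far on, so I shrink the slope once more by that factor. When you come at 3.0 h, I expect a split of 1.03, which means a target share of 49.3%. The two early asked times lie before the first reading, so I commit to no number there.

The forecast says 95.5%, 89.5% and 48.7%, holding that “concentration matters little for the share”. The flask gives 96.0%, 90.3% and 49.3%.

    starting material → intermediate (k = 0.263 /min)
    intermediate ⇌ target (K = 2.10, k = 0.628 /min)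
    intermediate ⇌ isomer of the product A (K = 2.40, k = 0.0228 /min)
    starting material + target → side product (k = 10.8 /M/min)
    target ⇌ isomer of the product B (K = 0.331, k = 0.586 /min)

The flask's split at 3.0 h is 1.03 against my 1.03. While starting material lasts, down to 0.229% at 0.300 h, it forms intermediate and also takes target into side product, which stands at 25.2% then and 25.3% at the end. Afterwards intermediate feeds isomer of the product A, which climbs from 7.46% to 27.1% while target slides from 37.3% to 26.4%. The neighbour flask with 39 mM ends with 23.0% target and a split of 1.03.

All runs are calculated on assumed constants, noise included.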